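**The problem**

The target is a biflavone ether. An acacetin unit (5,7-dihydroxy-4'-methoxyflavone) carries at C8 an oxygen that is bonded to C4' of ring B of a genkwanin unit (5-hydroxy-7-methoxyflavone). There is no stereocentre, so the synthesis turns on regiochemistry and on telling the oxygens apart.

Ring A of the acacetin unit is a benzene ring with five substituents: O1 on C8a, hydroxyls on C5 and C7, the aryloxy group on C8, and C4 on C4a. The aryloxy group must sit at C8 and not at C6. A finished 5,7-dioxygenated flavone does not distinguish these two positions, so the substituent order has to be fixed before ring C exists.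

The peripheral oxygens end in three states: free hydroxyl (C5, C7, C5''), methyl ether (C4', C7'') and diaryl ether. The groups masking the three hydroxyls must therefore come off without harming methyl ethers or the diaryl ether.

The free phloroglucinol-type rings oxidise and C-alkylate easily. Each 4-pyranone opens at C2 under hot hydroxide, and its C2=C3 bond can be over-reduced. The phenols are therefore freed last and the second flavone is built late.

The feature used here is the C2=C3 bond of ring C of the acacetin unit. C2 is bonded to O1 (which sits on C8a) and to the 4-methoxyphenyl group, and C3 is alpha to the C4 carbonyl on C4a. The bond is thus both an enol ether and an enone double bond. Cutting it leaves a 1-(4-methoxyphenyl)vinyl ether on O1 and a vinyl ketone on C4a, two terminal alkenes held ortho on ring A, which is the arrangement for ring-closing metathesis.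

**Retrosynthesis**

Target 24 is traced to its tri-O-benzyl ether 23 by cutting the benzyl–oxygen bonds at O5, O7 and O5''. Benzyl is preferred to methyl or MOM because hydrogenolysis cannot touch the methyl ethers at O4' and O7''. It is preferred to silyl or acyl groups because it survives every base, organometallic reagent and oxidant used earlier. The skeleton is unchanged, but all three sensitive phenols are masked. The forward step must cleave three benzyl ethers without reducing either C2=C3 bond.

In 23 the genkwanin unit is taken apart first, at O1''–C2'' (chalcone 22) and then at C2''–C3'' (aldehyde 19 and acetophenone 21). This order is forced. The chalcone route needs only hydroxide and catalytic iodine, which a finished flavone tolerates. The metathesis precursor of the acacetin unit needs vinylmagnesium bromide and Cp2Ti(μ-CH2)(μ-Cl)AlMe2, which no flavone would survive. A Baker–Venkataraman construction from the corresponding acid is the neighbouring cut. The aldehyde level is chosen because it can be carried as an acetal. The cut removes a whole flavone. Acetophenone 21 comes from commercial 20 by benzylation of one of its two equivalent hydroxyls, so that O5'' is unmasked together with the other benzyl ethers. The forward condensation must outrun hydroxide attack on C2 of the first pyranone.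

Aldehyde 19 is written as its ethylene acetal 18. Only the two C–O bonds of the dioxolane are involved. The forward hydrolysis must spare benzyl and methyl ethers, which dilute acid does.

Flavone 18 is opened at C2=C3 to diene 17. The neighbouring cuts, O1–C2 and C4–C4a, are established ones. The metathesis cut is chosen for three reasons:
- It closes the ring at neutral pH without oxidant, acid or base.
- It hangs each olefin half on an atom that is already in place (O1 and C4a), so the crowded ring A is complete before the ring forms.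
- It does not depend on the nucleophilicity of ring A.

Precursor 17 lacks ring C and is a plainly substituted arene. The forward step must join an electron-poor monosubstituted alkene with an electron-rich 1,1-disubstituted one. The phosphine-free complex RuCl2(=CH-C6H4-2-OiPr)(H2IMes) is specified instead of RuCl2(=CHPh)(H2IMes)(PCy3), because free PCy3 adds to vinyl ketones.

Enone 17 goes back to allylic alcohol 16, silyl ether 15 and ester 14. The vinyl ketone cannot be present when the enol ether is made, since Cp2Ti(μ-CH2)(μ-Cl)AlMe2 would methylenate a ketone before an ester. The ketone is therefore carried as a silyl-protected carbinol, and the C=CH2 bond of the enol ether is cut back to the carbonyl of a 4-methoxybenzoate. Other ways to a 1-arylvinyl aryl ether (O-vinylation, addition to an alkyne) lack precedent on hindered phenols. The forward methylenation must take a hindered ester in the presence of an acetal, a terminal alkene and an ionisable benzylic silyl ether.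

Ester 14 is cut at the ester C–O bond and the Si–O bond to diol 11 and acid chloride 12. Diol 11 is cut at the carbinol–vinyl C–C bond to salicylaldehyde 10. The forward acylation must choose the phenol over the carbinol, and the carbinol must be capped before the acyl group can migrate to it.

Aldehyde 10 is cut at the formyl–aryl bond to phenol 9. The phenol of 9 has one free ortho position, the future C4a. The other open ring carbon lies para to the hydroxyl and is not reached by magnesium-directed formylation.

Phenol 9 goes back through 8 and 7 to phenol 5 and 4-fluorobenzaldehyde 6, by cutting the diaryl ether C–O bond on the ring B side. There the para-formyl group makes 6 an SNAr electrophile. A cut on the ring A side would need an electrophilic tetraoxygenated arene. The formyl group serves twice, as activating group now and as C2'' later. The MOM group on the neighbouring oxygen keeps the future O1 out of the arylation. It is then removed (8) and the aldehyde masked (9).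

Phenol 5 goes back to 3, 2 and 1. The phenol oxygen of 5 replaces the formyl carbon of 3 by Baeyer–Villiger oxidation. The formyl group of 1 distinguishes its three hydroxyls: two are benzylated (2), and the chelated one is left for the MOM group (3). The aldehyde carbon of 1 thus marks the site of the C8 oxygen, and its chelated hydroxyl becomes O1.

**Roads not taken**

Alternative 1: The cut runs through ring B of the genkwanin unit, at C3'–C4' and C5'–C6', so that the benzene ring bearing the ether oxygen is built and not bought.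
- Forward key step: the aryl ethynyl ether A1 (the O-ethynyl derivative of phenol 5) and the 2-pyranone A2 undergo an inverse-demand [4+2] cycloaddition. A retro-[4+2] loss of the lactone bridge then gives the para-aryloxybenzoate A3.
- Merits: the polarity of the two partners fixes the para relation, and the hindered oxygen of ring A is already etherified before the arene is made.
- Weak points: A1 needs two further operations from 5 and is acid-labile. The ring it assembles is an ordinary para-disubstituted benzene, and the chosen route reaches the analogous ether 7 from 5 and 6 in one SNAr step. The cut also says nothing about ring C of the acacetin unit or the placement at C8.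
- Comparison: A3 is better in one respect. Its ester level would allow the genkwanin pyranone to be closed by a Baker–Venkataraman sequence without exposing a flavone to hydroxide. The chosen plan uses hydroxide in step 16 and keeps that sequence only as a fallback. Against this it has the shorter path to the diaryl ether.

Alternative 2: Three bonds of ring C of the genkwanin unit are cut at once: O1''–C8a'', C4''–C4a'' and O1''–C2''.
- Forward key step: fluoride releases an aryne from silyl triflate A4. The carboxylate of arylpropiolic acid A5 attacks it at the carbon remote from the flanking methoxy group. The aryl anion takes the acyl carbon, and the resulting phenoxide closes 6-endo onto the ynone to give biflavone A6.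
- Merits: it is highly convergent, the whole pyranone forms in one operation near neutral pH, and the methoxy group of the aryne directs both new bonds.
- Weak points: A6 has a methyl ether at O5'' where the target has a hydroxyl. A chelation-controlled demethylation must then be selective beside the methyl ethers at O4' and O7''. A5 needs a two-carbon homologation and carboxylation of aldehyde 19, and A4 is a multistep reagent. O-arylation without acyl transfer and 5-exo closure compete.
- Comparison: the route still needs 19, so it replaces only steps 15–17 and leaves the acacetin ring unsolved. In convergence and mildness it is at least the equal of steps 16 and 17. The chosen plan sets against it older reaction types, a benzyl group at O5'' that leaves in the final hydrogenolysis, and no extra steps to A4 and A5.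

Alternative 3: The cut is C4–C4a of the acacetin unit, with O1–C2 made beforehand.
- Forward key step: phenol A7 (the methyl ester counterpart of 8) adds to arylpropiolate A8. After release of the acid, the (Z)-acrylic acid A9 is activated as a mixed anhydride and acylates its own aryloxy ring at the only open ortho position, giving flavone ester A10.
- Merits: the tether through O1 fixes the regiochemistry as firmly as the chosen plan does. Every reaction type is known. It needs about three steps from A7, where the chosen route needs seven (steps 7–13) from 9, and it needs no acetal.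
- Weak points: the closure is strongly acidic and electrophilic on a ring with two benzyl ethers, so debenzylation, C-benzylation and acylation at C6 by the activating agent are risks. Only the Z isomer of A9 can close. The ester of A10 must still be converted into the second flavone.
- Comparison: on step count and precedent this is the stronger route. The chosen plan sets against it a ring closure without acid, base or oxidant, the aldehyde level for the genkwanin unit carried directly, and a flavone bond construction that does not rely on the nucleophilicity of ring A.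

Key step: step 13

Remark on the chemistry: the target has no stereocentre; the carbinol carbon made in step 8 is carried as a racemate (11, 13–16) and becomes the C4 carbonyl in step 12.

**Route**

Step 1
Reactants: 1 2,4,6-trihydroxybenzaldehyde
Product: 2 2,4-bis(benzyloxy)-6-hydroxybenzaldehyde
Conditions: BnBr (2.1 equiv), K2CO3, DMF, 0 °C to rt
Reagents that add atoms: benzyl bromide, BrCc1ccccc1
Why: Williamson etherification; the para hydroxyl and one ortho hydroxyl are alkylated, while the remaining ortho hydroxyl is hydrogen-bonded to the formyl group and is the least nucleophilic, so two equivalents should stop at the dibenzyl ether.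

Step 2
Reactants: 2 2,4-bis(benzyloxy)-6-hydroxybenzaldehyde
Product: 3 2,4-bis(benzyloxy)-6-(methoxymethoxy)benzaldehyde
Conditions: MOMCl, iPr2NEt, CH2Cl2, 0 °C to rt
Reagents that add atoms: chloromethyl methyl ether, COCCl
Why: O-alkylation of the chelated phenol as its MOM acetal; unlike an acyl or silyl group it cannot migrate to the neighbouring oxygen freed in step 3, and it survives peracid and hot carbonate.

Step 3
Reactants: 3 2,4-bis(benzyloxy)-6-(methoxymethoxy)benzaldehyde
Product: 5 2,4-bis(benzyloxy)-6-(methoxymethoxy)phenol, via aryl formate 4 (not isolated)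
Conditions: mCPBA, CH2Cl2, 0 °C to rt; aq. NaHCO3 wash; then K2CO3 (cat.), MeOH, rt
Reagents that add atoms: mCPBA, O=C(OO)c1cccc(Cl)c1
Why: Baeyer–Villiger (Dakin-type) oxidation; the trioxygenated aryl group migrates in preference to hydrogen, and the formate is cleaved by mild methanolysis.

Step 4
Reactants: 5 2,4-bis(benzyloxy)-6-(methoxymethoxy)phenol; 6 4-fluorobenzaldehyde
Product: 7 4-[2,4-bis(benzyloxy)-6-(methoxymethoxy)phenoxy]benzaldehyde
Conditions: K2CO3, DMF, 110 °C, argon
Reagents that add atoms: none
Why: Nucleophilic aromatic substitution through a Meisenheimer adduct; fluoride para to a formyl group is displaced even by 2,6-disubstituted phenoxides, and exclusion of air protects the electron-rich phenoxide.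

Step 5
Reactants: 7 4-[2,4-bis(benzyloxy)-6-(methoxymethoxy)phenoxy]benzaldehyde
Product: 8 4-[2,4-bis(benzyloxy)-6-hydroxyphenoxy]benzaldehyde
Conditions: conc. HCl (cat.), MeOH/THF, 50 °C; aqueous work-up
Reagents that add atoms: none
Why: Acid-catalysed acetal exchange of the MOM ether with methanol; benzyl ethers and the diaryl ether are inert, and any dimethyl acetal of the aldehyde reverts on aqueous work-up.

Step 6
Reactants: 8 4-[2,4-bis(benzyloxy)-6-hydroxyphenoxy]benzaldehyde
Product: 9 3,5-bis(benzyloxy)-2-[4-(1,3-dioxolan-2-yl)phenoxy]phenol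
Conditions: ethylene glycol, pTsOH·H2O (cat.), toluene, reflux, Dean–Stark
Reagents that add atoms: ethylene glycol, OCCO
Why: Acid-catalysed acetalisation with azeotropic removal of water; the dioxolane shields the aldehyde from the organomagnesium and titanium reagents to come.

Step 7
Reactants: 9 3,5-bis(benzyloxy)-2-[4-(1,3-dioxolan-2-yl)phenoxy]phenol
Product: 10 4,6-bis(benzyloxy)-3-[4-(1,3-dioxolan-2-yl)phenoxy]-2-hydroxybenzaldehyde
Conditions: MgCl2, Et3N, (CH2O)n, THF, reflux; pH 5 buffer work-up
Reagents that add atoms: paraformaldehyde (as formaldehyde), C=O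
Why: Magnesium-mediated ortho-formylation (Casnati–Skattebøl); the magnesium phenoxide delivers formaldehyde to the ortho carbon and a second formaldehyde oxidises the benzylic alkoxide by hydride transfer. Only one ortho position is free, so the formyl group must enter at the future C4a.

Step 8
Reactants: 10 4,6-bis(benzyloxy)-3-[4-(1,3-dioxolan-2-yl)phenoxy]-2-hydroxybenzaldehyde
Product: 11 3,5-bis(benzyloxy)-2-[4-(1,3-dioxolan-2-yl)phenoxy]-6-(1-hydroxyprop-2-en-1-yl)phenol (racemic)
Conditions: CH2=CHMgBr (3 equiv), THF, −78 to 0 °C; sat. NH4Cl at 0 °C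
Reagents that add atoms: vinylmagnesium bromide, C=C[Mg]Br
Why: Grignard 1,2-addition; the first equivalent deprotonates the phenol and further reagent adds to the chelated aldehyde. The carbinol centre is racemic and is erased in step 12; the ionisable diol is taken on without delay.

Step 9
Reactants: 11 3,5-bis(benzyloxy)-2-[4-(1,3-dioxolan-2-yl)phenoxy]-6-(1-hydroxyprop-2-en-1-yl)phenol (racemic); 12 4-methoxybenzoyl chloride
Product: 14 3,5-bis(benzyloxy)-2-[4-(1,3-dioxolan-2-yl)phenoxy]-6-{1-[(triethylsilyl)oxy]prop-2-en-1-yl}phenyl 4-methoxybenzoate (racemic), via hydroxy ester 13 (not isolated)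
Conditions: 12 (1.05 equiv), Et3N, CH2Cl2, −20 °C; then Et3SiCl, imidazole, 0 °C
Reagents that add atoms: chlorotriethylsilane, CC[Si](Cl)(CC)CC
Why: Chemoselective O-acylation of the phenol (no acyl-transfer catalyst, hindered secondary alcohol untouched), then silylation of the carbinol in the same flask. Ester 13 is thus never left with base long enough for O-to-O acyl migration.

Step 10
Reactants: 14 3,5-bis(benzyloxy)-2-[4-(1,3-dioxolan-2-yl)phenoxy]-6-{1-[(triethylsilyl)oxy]prop-2-en-1-yl}phenyl 4-methoxybenzoate (racemic)
Product: 15 triethyl({1-[4,6-bis(benzyloxy)-3-[4-(1,3-dioxolan-2-yl)phenoxy]-2-{[1-(4-methoxyphenyl)ethenyl]oxy}phenyl]prop-2-en-1-yl}oxy)silane (racemic)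
Conditions: Cp2Ti(μ-CH2)(μ-Cl)AlMe2 (1.3 equiv), pyridine, THF/toluene, −40 °C to rt; aq. NaOH quench
Reagents that add atoms: Tebbe reagent Cp2Ti(μ-CH2)(μ-Cl)AlMe2, C[Al-]1(C)C[Ti](C2C=CC=C2)(C2C=CC=C2)[Cl+]1
Why: Tebbe methylenation through Cp2Ti=CH2 and an oxatitanacyclobutane; aryl benzoates are standard substrates. Pyridine keeps the aluminium Lewis acid off the acetal and the silyloxy centre, and near-stoichiometric reagent at low temperature leaves the terminal alkene alone.

Step 11
Reactants: 15 triethyl({1-[4,6-bis(benzyloxy)-3-[4-(1,3-dioxolan-2-yl)phenoxy]-2-{[1-(4-methoxyphenyl)ethenyl]oxy}phenyl]prop-2-en-1-yl}oxy)silane (racemic)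
Product: 16 1-[4,6-bis(benzyloxy)-3-[4-(1,3-dioxolan-2-yl)phenoxy]-2-{[1-(4-methoxyphenyl)ethenyl]oxy}phenyl]prop-2-en-1-ol (racemic)
Conditions: Bu4NF, THF, 0 °C
Reagents that add atoms: none
Why: Fluoride-mediated desilylation; the medium is basic, so the acid-labile enol ether and acetal are not at risk.

Step 12
Reactants: 16 1-[4,6-bis(benzyloxy)-3-[4-(1,3-dioxolan-2-yl)phenoxy]-2-{[1-(4-methoxyphenyl)ethenyl]oxy}phenyl]prop-2-en-1-ol (racemic)
Product: 17 1-[4,6-bis(benzyloxy)-3-[4-(1,3-dioxolan-2-yl)phenoxy]-2-{[1-(4-methoxyphenyl)ethenyl]oxy}phenyl]prop-2-en-1-one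
Conditions: MnO2 (activated, excess), CH2Cl2, rt; filtered and used at once
Reagents that add atoms: none
Why: MnO2 oxidation of an allylic and benzylic alcohol under neutral heterogeneous conditions; the enol ether is not attacked, and the polymerisable aryl vinyl ketone is not stored.

Step 13
Reactants: 17 1-[4,6-bis(benzyloxy)-3-[4-(1,3-dioxolan-2-yl)phenoxy]-2-{[1-(4-methoxyphenyl)ethenyl]oxy}phenyl]prop-2-en-1-one
Product: 18 5,7-bis(benzyloxy)-8-[4-(1,3-dioxolan-2-yl)phenoxy]-2-(4-methoxyphenyl)-4H-chromen-4-one
Conditions: RuCl2(=CH-C6H4-2-OiPr)(H2IMes) (10 mol %), toluene (0.005 M), 80 °C, argon sparge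
Reagents that add atoms: none
Why: Proposed new method: ring-closing metathesis between an aryl vinyl ketone and a 1-aryl-1-aryloxyethene to give a 4-pyranone has not been shown, the closest known reaction types being the ruthenium-carbene ring-closing metathesis of methylenated aryl esters with a second alkene to benzofurans and 4H-chromenes and of acrylate esters to coumarins. The benzylidene should exchange first with the monosubstituted vinyl ketone, and the acyl-substituted carbene then adds [2+2] across the enol ether held ortho to it; cycloreversion of the ruthenacyclobutane gives the C2=C3 bond and RuCl2(=CH2)(H2IMes), which re-enters the cycle and leaves ethene as the only by-product. Pairing an electron-poor with an electron-rich alkene is the complementary combination that makes acrylate cross-metathesis selective, and the ortho tether allows a ring only through the metallacycle in which the carbene carbon bonds to the oxygen-bearing carbon. Ring C of the acacetin unit closes as a six-membered ring with both olefin carbons endocyclic, and loss of ethene together with the conjugation of the 4-pyranone should make the closure irreversible. The phosphine-free isopropoxybenzylidene complex is preferred to RuCl2(=CHPh)(H2IMes)(PCy3) because free PCy3 adds to vinyl ketones and to acyl carbenes and would drain the catalyst. No stereocentre is formed. The step needs ring closure to outrun cross-metathesis and polymerisation of the enone, which the ortho placement of the only two alkenes, high dilution and removal of ethene should secure, while the neutral medium leaves the benzyl ethers, the acetal and the electron-rich ring untouched. The place of the aryloxy group at C8 is not decided here: it follows from the enol ether oxygen being the phenol oxygen next to that carbon in 9.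

Step 14
Reactants: 18 5,7-bis(benzyloxy)-8-[4-(1,3-dioxolan-2-yl)phenoxy]-2-(4-methoxyphenyl)-4H-chromen-4-one
Product: 19 4-{[5,7-bis(benzyloxy)-2-(4-methoxyphenyl)-4-oxo-4H-chromen-8-yl]oxy}benzaldehyde
Conditions: 1 M aq. HCl, THF, rt
Reagents that add atoms: water, O
Why: Acid-catalysed acetal hydrolysis; dilute acid at room temperature leaves benzyl ethers, methyl ethers and the pyranone intact.

Step 15
Reactants: 20 1-(2,6-dihydroxy-4-methoxyphenyl)ethan-1-one
Product: 21 1-[2-(benzyloxy)-6-hydroxy-4-methoxyphenyl]ethan-1-one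
Conditions: BnBr (1.05 equiv), K2CO3, acetone, reflux
Reagents that add atoms: benzyl bromide, BrCc1ccccc1
Why: Williamson mono-O-benzylation; the two hydroxyls are equivalent, and after the first alkylation the remaining one is chelated to the acetyl carbonyl and resists a second.

Step 16
Reactants: 19 4-{[5,7-bis(benzyloxy)-2-(4-methoxyphenyl)-4-oxo-4H-chromen-8-yl]oxy}benzaldehyde; 21 1-[2-(benzyloxy)-6-hydroxy-4-methoxyphenyl]ethan-1-one
Product: 22 5,7-bis(benzyloxy)-8-(4-{(E)-3-[2-(benzyloxy)-6-hydroxy-4-methoxyphenyl]-3-oxoprop-1-en-1-yl}phenoxy)-2-(4-methoxyphenyl)-4H-chromen-4-one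
Conditions: KOH (aq., 50%), EtOH/THF, rt
Reagents that add atoms: none
Why: Claisen–Schmidt condensation; the enolate of 21 adds to the non-enolisable aldehyde and dehydration gives the conjugated E-enone, the thermodynamic isomer. Any flavanone formed by ring closure converges in step 17.

Step 17
Reactants: 22 5,7-bis(benzyloxy)-8-(4-{(E)-3-[2-(benzyloxy)-6-hydroxy-4-methoxyphenyl]-3-oxoprop-1-en-1-yl}phenoxy)-2-(4-methoxyphenyl)-4H-chromen-4-one
Product: 23 5,7-bis(benzyloxy)-8-{4-[5-(benzyloxy)-7-methoxy-4-oxo-4H-chromen-2-yl]phenoxy}-2-(4-methoxyphenyl)-4H-chromen-4-one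
Conditions: I2 (10 mol %), DMSO, 130 °C
Reagents that add atoms: none
Why: Iodine-catalysed oxidative cyclisation of a 2'-hydroxychalcone; oxa-Michael closure, alpha-iodination and loss of HI give the flavone, and DMSO reoxidises iodide so that only catalytic iodine meets the electron-rich rings.

Step 18
Reactants: 23 5,7-bis(benzyloxy)-8-{4-[5-(benzyloxy)-7-methoxy-4-oxo-4H-chromen-2-yl]phenoxy}-2-(4-methoxyphenyl)-4H-chromen-4-one
Product: 24 5,7-dihydroxy-8-[4-(5-hydroxy-7-methoxy-4-oxo-4H-chromen-2-yl)phenoxy]-2-(4-methoxyphenyl)-4H-chromen-4-one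
Conditions: H2 (1 atm), Pd/C (10%), THF/MeOH, rt
Reagents that add atoms: none
Why: Catalytic hydrogenolysis; benzyl aryl ethers are cleaved at atmospheric pressure faster than the flavone C2=C3 bonds are reduced, and methyl ethers and the diaryl ether are inert.

**Compound list**

1 | 2,4,6-trihydroxybenzaldehyde | O=Cc1c(O)cc(O)cc1O | starting material
2 | 2,4-bis(benzyloxy)-6-hydroxybenzaldehyde | O=Cc1c(O)cc(OCc2ccccc2)cc1OCc1ccccc1 | intermediate
3 | 2,4-bis(benzyloxy)-6-(methoxymethoxy)benzaldehyde | COCOc1cc(OCc2ccccc2)cc(OCc2ccccc2)c1C=O | intermediate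
4 | 2,4-bis(benzyloxy)-6-(methoxymethoxy)phenyl formate (not isolated) | COCOc1cc(OCc2ccccc2)cc(OCc2ccccc2)c1OC=O | intermediate
5 | 2,4-bis(benzyloxy)-6-(methoxymethoxy)phenol | COCOc1cc(OCc2ccccc2)cc(OCc2ccccc2)c1O | intermediate
6 | 4-fluorobenzaldehyde | O=Cc1ccc(F)cc1 | starting material
7 | 4-[2,4-bis(benzyloxy)-6-(methoxymethoxy)phenoxy]benzaldehyde | COCOc1cc(OCc2ccccc2)cc(OCc2ccccc2)c1Oc1ccc(C=O)cc1 | intermediate
8 | 4-[2,4-bis(benzyloxy)-6-hydroxyphenoxy]benzaldehyde | O=Cc1ccc(Oc2c(O)cc(OCc3ccccc3)cc2OCc2ccccc2)cc1 | intermediate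
9 | 3,5-bis(benzyloxy)-2-[4-(1,3-dioxolan-2-yl)phenoxy]phenol | Oc1cc(OCc2ccccc2)cc(OCc2ccccc2)c1Oc1ccc(C2OCCO2)cc1 | intermediate
10 | 4,6-bis(benzyloxy)-3-[4-(1,3-dioxolan-2-yl)phenoxy]-2-hydroxybenzaldehyde | O=Cc1c(O)c(Oc2ccc(C3OCCO3)cc2)c(OCc2ccccc2)cc1OCc1ccccc1 | intermediate
11 | 3,5-bis(benzyloxy)-2-[4-(1,3-dioxolan-2-yl)phenoxy]-6-(1-hydroxyprop-2-en-1-yl)phenol (racemic) | C=CC(O)c1c(O)c(Oc2ccc(C3OCCO3)cc2)c(OCc2ccccc2)cc1OCc1ccccc1 | intermediate
12 | 4-methoxybenzoyl chloride | COc1ccc(C(=O)Cl)cc1 | starting material
13 | 3,5-bis(benzyloxy)-2-[4-(1,3-dioxolan-2-yl)phenoxy]-6-(1-hydroxyprop-2-en-1-yl)phenyl 4-methoxybenzoate (racemic, not isolated) | C=CC(O)c1c(OC(=O)c2ccc(OC)cc2)c(Oc2ccc(C3OCCO3)cc2)c(OCc2ccccc2)cc1OCc1ccccc1 | intermediate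
14 | 3,5-bis(benzyloxy)-2-[4-(1,3-dioxolan-2-yl)phenoxy]-6-{1-[(triethylsilyl)oxy]prop-2-en-1-yl}phenyl 4-methoxybenzoate (racemic) | C=CC(O[Si](CC)(CC)CC)c1c(OC(=O)c2ccc(OC)cc2)c(Oc2ccc(C3OCCO3)cc2)c(OCc2ccccc2)cc1OCc1ccccc1 | intermediate
15 | triethyl({1-[4,6-bis(benzyloxy)-3-[4-(1,3-dioxolan-2-yl)phenoxy]-2-{[1-(4-methoxyphenyl)ethenyl]oxy}phenyl]prop-2-en-1-yl}oxy)silane (racemic) | C=CC(O[Si](CC)(CC)CC)c1c(OC(=C)c2ccc(OC)cc2)c(Oc2ccc(C3OCCO3)cc2)c(OCc2ccccc2)cc1OCc1ccccc1 | intermediate
16 | 1-[4,6-bis(benzyloxy)-3-[4-(1,3-dioxolan-2-yl)phenoxy]-2-{[1-(4-methoxyphenyl)ethenyl]oxy}phenyl]prop-2-en-1-ol (racemic) | C=CC(O)c1c(OC(=C)c2ccc(OC)cc2)c(Oc2ccc(C3OCCO3)cc2)c(OCc2ccccc2)cc1OCc1ccccc1 | intermediate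
17 | 1-[4,6-bis(benzyloxy)-3-[4-(1,3-dioxolan-2-yl)phenoxy]-2-{[1-(4-methoxyphenyl)ethenyl]oxy}phenyl]prop-2-en-1-one | C=CC(=O)c1c(OC(=C)c2ccc(OC)cc2)c(Oc2ccc(C3OCCO3)cc2)c(OCc2ccccc2)cc1OCc1ccccc1 | intermediate
18 | 5,7-bis(benzyloxy)-8-[4-(1,3-dioxolan-2-yl)phenoxy]-2-(4-methoxyphenyl)-4H-chromen-4-one | COc1ccc(-c2cc(=O)c3c(OCc4ccccc4)cc(OCc4ccccc4)c(Oc4ccc(C5OCCO5)cc4)c3o2)cc1 | intermediate
19 | 4-{[5,7-bis(benzyloxy)-2-(4-methoxyphenyl)-4-oxo-4H-chromen-8-yl]oxy}benzaldehyde | COc1ccc(-c2cc(=O)c3c(OCc4ccccc4)cc(OCc4ccccc4)c(Oc4ccc(C=O)cc4)c3o2)cc1 | intermediate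
20 | 1-(2,6-dihydroxy-4-methoxyphenyl)ethan-1-one | CC(=O)c1c(O)cc(OC)cc1O | starting material
21 | 1-[2-(benzyloxy)-6-hydroxy-4-methoxyphenyl]ethan-1-one | CC(=O)c1c(O)cc(OC)cc1OCc1ccccc1 | intermediate
22 | 5,7-bis(benzyloxy)-8-(4-{(E)-3-[2-(benzyloxy)-6-hydroxy-4-methoxyphenyl]-3-oxoprop-1-en-1-yl}phenoxy)-2-(4-methoxyphenyl)-4H-chromen-4-one | COc1ccc(-c2cc(=O)c3c(OCc4ccccc4)cc(OCc4ccccc4)c(Oc4ccc(/C=C/C(=O)c5c(O)cc(OC)cc5OCc5ccccc5)cc4)c3o2)cc1 | intermediate
23 | 5,7-bis(benzyloxy)-8-{4-[5-(benzyloxy)-7-methoxy-4-oxo-4H-chromen-2-yl]phenoxy}-2-(4-methoxyphenyl)-4H-chromen-4-one | COc1ccc(-c2cc(=O)c3c(OCc4ccccc4)cc(OCc4ccccc4)c(Oc4ccc(-c5cc(=O)c6c(OCc7ccccc7)cc(OC)cc6o5)cc4)c3o2)cc1 | intermediate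
24 | 5,7-dihydroxy-8-[4-(5-hydroxy-7-methoxy-4-oxo-4H-chromen-2-yl)phenoxy]-2-(4-methoxyphenyl)-4H-chromen-4-one | COc1ccc(-c2cc(=O)c3c(O)cc(O)c(Oc4ccc(-c5cc(=O)c6c(O)cc(OC)cc6o5)cc4)c3o2)cc1 | target

**Step count and risk**

Total step count: 18. Longest linear sequence: 17 steps (steps 1–14 and 16–18); step 15 is a one-step side branch.

Least certain steps:

Step 13 (key step, proposed new method). The catalytic cycle may stall. Ruthenium can be transferred to the alkoxy-bearing carbon of the enol ether, giving a heteroatom-stabilised carbene that turns over slowly. The short-lived acyl carbene can decay before it cyclises. Thermal oligomerisation of the vinyl ketone can consume the substrate at 80 °C.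

The fallback closes the same C2=C3 bond at the alcohol oxidation level, using known chemistry. It sets out from 15. Treatment with the second-generation Grubbs catalyst RuCl2(=CHPh)(H2IMes)(PCy3) in toluene at 60 °C is the known ring-closing metathesis of a methylenated aryl ester with an unactivated terminal alkene. It should give triethyl{[5,7-bis(benzyloxy)-8-[4-(1,3-dioxolan-2-yl)phenoxy]-2-(4-methoxyphenyl)-4H-chromen-4-yl]oxy}silane F1. Bu4NF in THF at 0 °C would then free 5,7-bis(benzyloxy)-8-[4-(1,3-dioxolan-2-yl)phenoxy]-2-(4-methoxyphenyl)-4H-chromen-4-ol F2. MnO2 in CH2Cl2 would oxidise this doubly activated alcohol to 18, where the route resumes.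

Step 10. Methylenation of the doubly ortho-substituted ester may be slow. The aluminium Lewis acid may then ionise the benzylic silyl ether or open the acetal. The titanium methylidene may engage the terminal alkene, or the titanacycle may fragment with loss of the phenoxide.

The fallback gives up the enol ether and reaches the same flavone by a known ynone cyclisation. It sets out from 10. Lithium (4-methoxyphenyl)acetylide (from 4-ethynylanisole and n-BuLi, 2.5 equiv, THF, −78 °C) would add to the aldehyde to give 3,5-bis(benzyloxy)-2-[4-(1,3-dioxolan-2-yl)phenoxy]-6-[1-hydroxy-3-(4-methoxyphenyl)prop-2-yn-1-yl]phenol F3. MnO2 would oxidise the propargylic alcohol to 1-{4,6-bis(benzyloxy)-3-[4-(1,3-dioxolan-2-yl)phenoxy]-2-hydroxyphenyl}-3-(4-methoxyphenyl)prop-2-yn-1-one F4. Et2NH in EtOH would add to the ynone, and the phenol would displace the amine in a 6-endo closure to 18.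

Step 9. Before the carbinol is silylated, the acyl group may migrate from the phenol oxygen to the neighbouring carbinol oxygen through a six-membered transition state. The freed phenoxide can then expel the benzylic ester and form an ortho-quinone methide.

The fallback separates the two oxygens by their silyl ether reactivity. It sets out from 11. Et3SiCl (2.5 equiv) and imidazole in DMF would give {3,5-bis(benzyloxy)-2-[4-(1,3-dioxolan-2-yl)phenoxy]-6-{1-[(triethylsilyl)oxy]prop-2-en-1-yl}phenoxy}triethylsilane F5. K2CO3 in MeOH at 0 °C would cleave only the aryl silyl ether to give 3,5-bis(benzyloxy)-2-[4-(1,3-dioxolan-2-yl)phenoxy]-6-{1-[(triethylsilyl)oxy]prop-2-en-1-yl}phenol F6. Acylation with 12 (Et3N, catalytic 4-(dimethylamino)pyridine, CH2Cl2) would return to 14.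

Step 16. Hydroxide may add to C2 of the existing pyranone and open it by retro-Claisen cleavage during a slow condensation of the hindered acetophenone enolate.

The fallback avoids hydroxide by a Baker–Venkataraman sequence. It sets out from 19. NaClO2, NaH2PO4 and 2-methylbut-2-ene in t-BuOH/THF/H2O would give 4-{[5,7-bis(benzyloxy)-2-(4-methoxyphenyl)-4-oxo-4H-chromen-8-yl]oxy}benzoic acid F7. Esterification with 21 (EDC·HCl, 4-(dimethylamino)pyridine, CH2Cl2) would give 2-acetyl-3-(benzyloxy)-5-methoxyphenyl 4-{[5,7-bis(benzyloxy)-2-(4-methoxyphenyl)-4-oxo-4H-chromen-8-yl]oxy}benzoate F8. LiN(SiMe3)2 in THF (−78 to 0 °C) would effect the acyl shift to 1-[2-(benzyloxy)-6-hydroxy-4-methoxyphenyl]-3-(4-{[5,7-bis(benzyloxy)-2-(4-methoxyphenyl)-4-oxo-4H-chromen-8-yl]oxy}phenyl)propane-1,3-dione F9. Catalytic H2SO4 in AcOH would cyclodehydrate it to 23, where the route resumes.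

**Further compounds**

F1 | step 13 | triethyl{[5,7-bis(benzyloxy)-8-[4-(1,3-dioxolan-2-yl)phenoxy]-2-(4-methoxyphenyl)-4H-chromen-4-yl]oxy}silane (racemic) | CC[Si](CC)(CC)OC1C=C(c2ccc(OC)cc2)Oc2c(Oc3ccc(C4OCCO4)cc3)c(OCc3ccccc3)cc(OCc3ccccc3)c21
F2 | step 13 | 5,7-bis(benzyloxy)-8-[4-(1,3-dioxolan-2-yl)phenoxy]-2-(4-methoxyphenyl)-4H-chromen-4-ol (racemic) | OC1C=C(c2ccc(OC)cc2)Oc2c(Oc3ccc(C4OCCO4)cc3)c(OCc3ccccc3)cc(OCc3ccccc3)c21
F3 | step 10 | 3,5-bis(benzyloxy)-2-[4-(1,3-dioxolan-2-yl)phenoxy]-6-[1-hydroxy-3-(4-methoxyphenyl)prop-2-yn-1-yl]phenol (racemic) | COc1ccc(C#CC(O)c2c(O)c(Oc3ccc(C4OCCO4)cc3)c(OCc3ccccc3)cc2OCc2ccccc2)cc1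
F4 | step 10 | 1-{4,6-bis(benzyloxy)-3-[4-(1,3-dioxolan-2-yl)phenoxy]-2-hydroxyphenyl}-3-(4-methoxyphenyl)prop-2-yn-1-one | COc1ccc(C#CC(=O)c2c(O)c(Oc3ccc(C4OCCO4)cc3)c(OCc3ccccc3)cc2OCc2ccccc2)cc1
F5 | step 9 | {3,5-bis(benzyloxy)-2-[4-(1,3-dioxolan-2-yl)phenoxy]-6-{1-[(triethylsilyl)oxy]prop-2-en-1-yl}phenoxy}triethylsilane (racemic) | C=CC(O[Si](CC)(CC)CC)c1c(O[Si](CC)(CC)CC)c(Oc2ccc(C3OCCO3)cc2)c(OCc2ccccc2)cc1OCc1ccccc1
F6 | step 9 | 3,5-bis(benzyloxy)-2-[4-(1,3-dioxolan-2-yl)phenoxy]-6-{1-[(triethylsilyl)oxy]prop-2-en-1-yl}phenol (racemic) | C=CC(O[Si](CC)(CC)CC)c1c(O)c(Oc2ccc(C3OCCO3)cc2)c(OCc2ccccc2)cc1OCc1ccccc1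
F7 | step 16 | 4-{[5,7-bis(benzyloxy)-2-(4-methoxyphenyl)-4-oxo-4H-chromen-8-yl]oxy}benzoic acid | COc1ccc(-c2cc(=O)c3c(OCc4ccccc4)cc(OCc4ccccc4)c(Oc4ccc(C(=O)O)cc4)c3o2)cc1
F8 | step 16 | 2-acetyl-3-(benzyloxy)-5-methoxyphenyl 4-{[5,7-bis(benzyloxy)-2-(4-methoxyphenyl)-4-oxo-4H-chromen-8-yl]oxy}benzoate | COc1ccc(-c2cc(=O)c3c(OCc4ccccc4)cc(OCc4ccccc4)c(Oc4ccc(C(=O)Oc5cc(OC)cc(OCc6ccccc6)c5C(C)=O)cc4)c3o2)cc1
F9 | step 16 | 1-[2-(benzyloxy)-6-hydroxy-4-methoxyphenyl]-3-(4-{[5,7-bis(benzyloxy)-2-(4-methoxyphenyl)-4-oxo-4H-chromen-8-yl]oxy}phenyl)propane-1,3-dione | COc1ccc(-c2cc(=O)c3c(OCc4ccccc4)cc(OCc4ccccc4)c(Oc4ccc(C(=O)CC(=O)c5c(O)cc(OC)cc5OCc5ccccc5)cc4)c3o2)cc1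
A1 | alternative 1 | 1,5-bis(benzyloxy)-2-(ethynyloxy)-3-(methoxymethoxy)benzene | C#COc1c(OCOC)cc(OCc2ccccc2)cc1OCc1ccccc1
A2 | alternative 1 | methyl 2-oxo-2H-pyran-5-carboxylate (methyl coumalate) | COC(=O)C1=COC(=O)C=C1
A3 | alternative 1 | methyl 4-[2,4-bis(benzyloxy)-6-(methoxymethoxy)phenoxy]benzoate | COC(=O)c1ccc(Oc2c(OCOC)cc(OCc3ccccc3)cc2OCc2ccccc2)cc1
A4 | alternative 2 | 3,5-dimethoxy-2-(trimethylsilyl)phenyl trifluoromethanesulfonate | COc1cc(OC)c([Si](C)(C)C)c(OS(=O)(=O)C(F)(F)F)c1
A5 | alternative 2 | 3-(4-{[5,7-bis(benzyloxy)-2-(4-methoxyphenyl)-4-oxo-4H-chromen-8-yl]oxy}phenyl)prop-2-ynoic acid | COc1ccc(-c2cc(=O)c3c(OCc4ccccc4)cc(OCc4ccccc4)c(Oc4ccc(C#CC(=O)O)cc4)c3o2)cc1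
A6 | alternative 2 | 5,7-bis(benzyloxy)-8-[4-(5,7-dimethoxy-4-oxo-4H-chromen-2-yl)phenoxy]-2-(4-methoxyphenyl)-4H-chromen-4-one | COc1ccc(-c2cc(=O)c3c(OCc4ccccc4)cc(OCc4ccccc4)c(Oc4ccc(-c5cc(=O)c6c(OC)cc(OC)cc6o5)cc4)c3o2)cc1
A7 | alternative 3 | methyl 4-[2,4-bis(benzyloxy)-6-hydroxyphenoxy]benzoate | COC(=O)c1ccc(Oc2c(O)cc(OCc3ccccc3)cc2OCc2ccccc2)cc1
A8 | alternative 3 | tert-butyl 3-(4-methoxyphenyl)prop-2-ynoate | COc1ccc(C#CC(=O)OC(C)(C)C)cc1
A9 | alternative 3 | (Z)-3-{3,5-bis(benzyloxy)-2-[4-(methoxycarbonyl)phenoxy]phenoxy}-3-(4-methoxyphenyl)prop-2-enoic acid | COC(=O)c1ccc(Oc2c(O/C(=C\C(=O)O)c3ccc(OC)cc3)cc(OCc3ccccc3)cc2OCc2ccccc2)cc1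
A10 | alternative 3 | methyl 4-{[5,7-bis(benzyloxy)-2-(4-methoxyphenyl)-4-oxo-4H-chromen-8-yl]oxy}benzoate | COc1ccc(-c2cc(=O)c3c(OCc4ccccc4)cc(OCc4ccccc4)c(Oc4ccc(C(=O)OC)cc4)c3o2)cc1
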